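**Retrosynthetic overview**
- Tsangin C ⇒ cut the ester C–O bond: enantioselective aroyl transfer from 3,4,5-trimethoxybenzoic acid to the racemic anti aldol, with the catalyst acylating only the (3S,4R) enantiomer (key step).
- Racemic anti aldol ⇒ hydroxyl-directed hydrogenation of the α-methylene-β-hydroxy ketone, which fixes the anti relationship between the methyl and the carbinol.
- α-Methylene-β-hydroxy ketone ⇒ Morita–Baylis–Hillman coupling of 3,4,5-trimethoxybenzaldehyde with methyl vinyl ketone.
- No ring is built; both aromatic rings are bought intact.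

Assumption: racemic intermediates are marked rac and written with the SMILES of the enantiomer that maps onto the target. The aldol is numbered as a butan-2-one (C3 carries the methyl, C4 the oxygen), so the target's (1R,2S) ester descriptors equal (4R,3S) in that numbering. The acylation sense of (R)-BTM is taken from simple 1-arylalkanols, where it acylates the R carbinol faster; if it proves opposite here, (S)-BTM is used.

**Step 1**
Reactants: 1 3,4,5-trimethoxybenzaldehyde; 2 methyl vinyl ketone (but-3-en-2-one)
Product: 3 rac-3-[hydroxy(3,4,5-trimethoxyphenyl)methyl]but-3-en-2-one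
Conditions: DABCO (0.3 equiv), 2 (3 equiv, added in three portions), THF, 23 °C, 3–5 d
Reagents that add atoms: none
Why: Morita–Baylis–Hillman reaction, in which DABCO adds to the enone, the resulting zwitterionic enolate adds to the aldehyde and the amine is eliminated; the carbinol centre forms racemic.

**Step 2**
Reactants: 3 rac-3-[hydroxy(3,4,5-trimethoxyphenyl)methyl]but-3-en-2-one
Product: 4 rac-(3S*,4R*)-4-hydroxy-3-methyl-4-(3,4,5-trimethoxyphenyl)butan-2-one
Conditions: [Rh(nbd)(dppb)]BF4 (2 mol%), H2 (5 atm), CH2Cl2, 20 °C
Reagents that add atoms: none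
Why: Hydroxyl-directed homogeneous hydrogenation (Brown type), in which OH and alkene chelate the cationic monovalent rhodium and H2 is delivered to the alkene face that minimises allylic strain in the chelate, so the C3 methyl centre is set anti to C4 (dr of about 20:1 or better expected).

**Step 3**
Reactants: 4 rac-(3S*,4R*)-4-hydroxy-3-methyl-4-(3,4,5-trimethoxyphenyl)butan-2-one; 5 3,4,5-trimethoxybenzoic acid
Product: 7 Tsangin C, via 3,4,5-trimethoxybenzoic pivalic anhydride 6 (not isolated)
Conditions: 5 (0.55 equiv), Piv2O (0.6 equiv), iPr2NEt (1.2 equiv), (R)-BTM (10 mol%), Na2SO4, CHCl3, 0 → 23 °C; quench at about 45–48% conversion (HPLC), dilute citric acid wash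
Reagents that add atoms: none
Why: Proposed new method: an isothiourea-catalysed enantioselective aroyl transfer to a racemic anti aldol. (R)-Benzotetramisole attacks the unhindered aroyl carbonyl of mixed anhydride 6 to give an N-aroyl isothiouronium pivalate. The (4R) alcohol reacts fast because its electron-rich trimethoxyphenyl ring stacks on the cationic catalyst (cation–π), its branched C3 substituent points away, and pivalate acts as general base. The (3R,4S) enantiomer is left, so the ester C–O bond is formed and the absolute configuration at C3 and C4 is fixed by selection in one operation. The closest known reaction type is the isothiourea-catalysed acylative kinetic resolution of 1-arylalkanols with aliphatic anhydrides or aliphatic acid/pivalic anhydride mixtures, not yet shown for aroyl donors or for β-hydroxy ketones bearing two stereocentres.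

**Compound list**
1 | 3,4,5-trimethoxybenzaldehyde | COc1cc(C=O)cc(OC)c1OC | starting material
2 | methyl vinyl ketone (but-3-en-2-one) | CC(=O)C=C | starting material
3 | rac-3-[hydroxy(3,4,5-trimethoxyphenyl)methyl]but-3-en-2-one (racemate) | CC(=O)C(=C)C(O)c1cc(OC)c(OC)c(OC)c1 | intermediate
4 | rac-(3S*,4R*)-4-hydroxy-3-methyl-4-(3,4,5-trimethoxyphenyl)butan-2-one (anti aldol, racemate; SMILES shows the 3S,4R enantiomer) | O[C@@H](c1cc(OC)c(OC)c(OC)c1)[C@H](C)C(C)=O | intermediate
5 | 3,4,5-trimethoxybenzoic acid | COc1cc(C(=O)O)cc(OC)c1OC | starting material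
6 | 3,4,5-trimethoxybenzoic pivalic anhydride | COc1cc(C(=O)OC(=O)C(C)(C)C)cc(OC)c1OC | intermediate
7 | Tsangin C, (1R,2S)-2-methyl-3-oxo-1-(3,4,5-trimethoxyphenyl)butyl 3,4,5-trimethoxybenzoate | COc1cc(C(=O)O[C@@H](c2cc(OC)c(OC)c(OC)c2)[C@H](C)C(C)=O)cc(OC)c1OC | target

**Totals**
Total step count: 3. Longest linear sequence: 3 steps (1 → 3 → 4 → 7).

**Steps most likely to fail and their fallbacks**

Step 3 (proposed new step). Risks:
- The electron-rich aroyl isothiouronium may react slowly with the hindered alcohol.
- The selectivity factor may be too low for a high ee at useful conversion.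
- The β-aroyloxy ketone may eliminate to the enone if left with base.
- The yield is capped at 50% by design.

Fallback by known chemistry, moving the stereocontrol to a C–C bond formation. It sets out from 1. Asymmetric crotylboration uses (E)-crotyl-B(Ipc)2, made from trans-but-2-ene, nBuLi/KOtBu, (+)-Ipc2BOMe (from (−)-α-pinene) and BF3·OEt2, in THF at −78 °C with NaOH/H2O2 work-up. The closed chair transition state gives the anti alcohol (1R,2R)-2-methyl-1-(3,4,5-trimethoxyphenyl)but-3-en-1-ol F3. Plain acylation with 3,4,5-trimethoxybenzoyl chloride, pyridine and DMAP (cat.) in CH2Cl2 at 0 °C gives (1R,2R)-2-methyl-1-(3,4,5-trimethoxyphenyl)but-3-en-1-yl 3,4,5-trimethoxybenzoate F4. Tsuji–Wacker oxidation of the terminal alkene (PdCl2 10 mol%, CuCl 1 equiv, O2 1 atm, DMF/H2O 7:1, 23 °C) gives the methyl ketone. The fallback comes back to the route at 7.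

Step 1. Risks:
- The electron-rich aldehyde reacts slowly.
- Methyl vinyl ketone dimerises or oligomerises under amine catalysis.

Fallback with a Lewis-acid mechanism in place of amine catalysis. It sets out from 1 and 2. TiCl4 (1.3 equiv) in CH2Cl2 at −78 → 0 °C adds chloride to the enone, and the titanium enolate adds to the activated aldehyde. This gives 3-(chloromethyl)-4-hydroxy-4-(3,4,5-trimethoxyphenyl)butan-2-one F1. DBU (1.1 equiv) in CH2Cl2 at 0 °C then eliminates HCl. The fallback comes back to the route at 3.

Step 2. Risks:
- Rhodium may isomerise the allylic alcohol to the 1,3-diketone.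
- The diastereoselectivity may erode.
- The catalyst may be inhibited by binding to the electron-rich arene.

Fallback that replaces hydrogenation by an anti-selective C–C construction. It sets out from 1. (E)-Crotylboronic acid pinacol ester (1.2 equiv) in toluene at 23 °C reacts through a chair transition state to give rac-(1R*,2R*)-2-methyl-1-(3,4,5-trimethoxyphenyl)but-3-en-1-ol F2. Tsuji–Wacker oxidation (PdCl2 10 mol%, CuCl 1 equiv, O2 1 atm, DMF/H2O 7:1, 23 °C) converts the vinyl group into the methyl ketone. The fallback comes back to the route at 4, which then enters step 3.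

**Further compounds**
F1 | step 1 | 3-(chloromethyl)-4-hydroxy-4-(3,4,5-trimethoxyphenyl)butan-2-one (racemic diastereomer mixture, mainly syn) | CC(=O)C(CCl)C(O)c1cc(OC)c(OC)c(OC)c1
F2 | step 2 | rac-(1R*,2R*)-2-methyl-1-(3,4,5-trimethoxyphenyl)but-3-en-1-ol (racemate; SMILES shows the 1R,2R enantiomer) | O[C@@H](c1cc(OC)c(OC)c(OC)c1)[C@H](C)C=C
F3 | step 3 | (1R,2R)-2-methyl-1-(3,4,5-trimethoxyphenyl)but-3-en-1-ol (single enantiomer) | O[C@@H](c1cc(OC)c(OC)c(OC)c1)[C@H](C)C=C
F4 | step 3 | (1R,2R)-2-methyl-1-(3,4,5-trimethoxyphenyl)but-3-en-1-yl 3,4,5-trimethoxybenzoate | COc1cc(C(=O)O[C@@H](c2cc(OC)c(OC)c(OC)c2)[C@H](C)C=C)cc(OC)c1OC
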